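Two flasks, two questions each: which species holds the most substrate at the end, and how much.

| setting | ochre | amber | Tuesday's | Wednesday's |
|---|---|---|---|---|
| substrate | 0.40 M | 0.40 M | 0.40 M | 0.40 M |
| reagent | 0.72 M | 2.6 M | 1.00 M | 3.00 M |
| remark | run made earlier | run made earlier |  |  |
| time |  |  | 3.0 min | 3.0 min |

| run | time / s | intermediate B / % | intermediate C / % | intermediate E / % | intermediate A / % | substrate / % | target / % |
|---|---|---|---|---|---|---|---|
| ochre | 25.0 | 0.4 | 16.1 | 2.3 | 6.7 | 76.0 | 0 |
| ochre | 50.0 | 2.8 | 25.2 | 2.6 | 8.6 | 61.1 | 0 |
| ochre | 80.0 | 4.1 | 33.1 | 7.0 | 9.7 | 47.6 | 0.4 |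
| ochre | 90.0 | 4.7 | 34.8 | 4.7 | 12.7 | 43.3 | 0.3 |
| ochre | 120 | 4.7 | 38.9 | 8.9 | 14.4 | 33.5 | 0.5 |
| amber | 25.0 | 3.2 | 37.8 | 8.6 | 3.7 | 47.2 | 0 |
| amber | 50.0 | 2.2 | 44.2 | 23.5 | 4.5 | 23.5 | 0.8 |
| amber | 80.0 | 3.7 | 45.2 | 38.8 | 3.1 | 11.2 | 1.2 |
| amber | 90.0 | 4.1 | 43.0 | 40.1 | 1.3 | 7.6 | 0.8 |
| amber | 120 | 5.2 | 39.6 | 46.8 | 2.4 | 6.6 | 1.5 |

(standard deviation of a reading: 1 percentage point)

* which of these there is most of at the end, counted by the substrate in it, Tuesday's (intermediate B / substrate / intermediate E / intermediate C / intermediate A)
* which of these there is most of at the end, counted by the substrate in it, Wednesday's (intermediate B / substrate / intermediate E / intermediate C / intermediate A)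
* final amount of the leader among these, as a percentage of the substrate charged, in Tuesday's
* final amount of the leader among these, as a percentage of the substrate charged, in Wednesday's

- a reading or a percentage of target counts all its forms, free or not

In the amber run intermediate C flattens while intermediate E climbs past it, which reads as C taking up a second reagent, reversibly. Free reagent at the last amber reading is the charge less one reagent per C, B and target and two per E, so 2.04 M. That reading gives 1.73 M for the crossing concentration c*, the free reagent at which c(intermediate E) equals c(intermediate C), so that c(E)/c(C) = c(reagent)/c*. The ratio was higher at the last reading than at 80.0 s, so c* may lie lower.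

With the main step by itself, substrate plus reagent giving C, C leads both flasks.

Adding the balance separates them. Wednesday's free reagent comes to about 2.40 M, counting a second reagent for about half the substrate, which is above c*, so E takes 58.2% of the pool of C and E. Tuesday's comes to about 0.600 M, counting one reagent per substrate charged, which is below c*, so E takes 25.8%.

The remaining steps lower the numbers. Substrate loss is taken as pseudo-first-order, with its rate constant on a straight line in reagent through ochre and amber; interpolated on that line, it leaves 13.5% on Tuesday's, and extrapolated beyond amber, it leaves 1.01% on Wednesday's. Intermediates A and B and target are taken at their last readings, ochre for Tuesday's and amber for Wednesday's. This reckoning ends at C with 49.7% on Tuesday's and E with 52.3% on Wednesday's.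

The forecast, on the ground of a step “approaching a balance”, named for Tuesday's intermediate C at 45%, lower than this reckoning, and for Wednesday's intermediate E at 56%, higher than it.

Tuesday's flask gives intermediate C at 48.2%. Wednesday's flask gives intermediate E at 57.1%.

    intermediate B → target (k = 0.00459 s⁻¹)
    reagent + intermediate A → intermediate B (k = 0.00959 M⁻¹ s⁻¹)
    crystals ⇌ target, rate k3*(cs3 - [target]) while solid is left; crystals form when [target] > cs3 (solubility = 4.30 mM, k = 0.0514 s⁻¹)
    reagent + intermediate C ⇌ intermediate E (K = 0.753 M⁻¹, k = 0.00769 M⁻¹ s⁻¹)
    target → over-reaction product (k = 2.73 × 10⁻⁵ s⁻¹)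
    intermediate A ⇌ intermediate D (K = 0.109, k = 0.00203 s⁻¹)
    target ⇌ isomer of the product (K = 2.66, k = 0.00523 s⁻¹)
    substrate + reagent → intermediate C (k = 0.0110 M⁻¹ s⁻¹)
    substrate ⇌ intermediate A (K = 2.22, k = 0.00297 s⁻¹)

Wednesday's ends with 2.38 M of free reagent, above c*, and with c(E)/c(C) at 1.69, where c* gives 1.38. The neighbour charged with 1.8 M of reagent, other charges and the time held, reckons to 1.20 M of free reagent, below c*, so C should lead there, with E at 41.0% of the pool. That flask keeps 1.28 M of free reagent and ends with intermediate C at 45.5% and intermediate E at 37.5%.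

The runs were generated by integration for an exercise; the scatter is artificial.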